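**Strategy.** The cycloheptanone (C3a–C4–C5–C6–C7–C8–C8a of the cyclohepta[b]furan core) is cut at C5–C6 and C3a–C8a into a C3a–C5 vinylcarbene and a C6–C8a diene. One rhodium-catalysed cyclopropanation/Cope sequence between a vinyldiazoacetate and a (1E,3Z)-1-alkoxy-3-siloxypentadiene forms both bonds, closes the seven-membered ring and sets C3a, C6 and C8a all-cis and enantioselectively. It exploits the 1,3-dioxygenated C5/C7 pair flanking the C6 methyl and the cis C8a–O/C3a–C relationship of the lactone. The siloxy group then delivers the C7 carbonyl and the C8 oxygen; the carbenoid ester, a placeholder that keeps C5 inert, is excised by Curtius rearrangement.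

Key step: step 5

Remark: locants C3a to C8a are those of the cyclohepta[b]furan core of the target (C8a carries the lactone oxygen, C3a the methylidene-bearing carbon).
Remark: the sense of induction of Rh2(S-DOSP)4 is assigned by analogy with styrene cyclopropanation (here the S catalyst should give cyclopropane 10); if the siloxydiene responds in the opposite sense, the enantiomeric catalyst is used.
Remark: boronate 6 is taken as a purchasable building block (otherwise it is made from methyl propiolate and pinacolborane).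

Step 1
Reactants: 1 pent-1-yn-3-one; 2 4-methoxybenzyl alcohol
Product: 3 (1E)-1-[(4-methoxyphenyl)methoxy]pent-1-en-3-one
Conditions: DABCO (10 mol%), CH2Cl2, 0 °C to rt
Reagents that add atoms: none
Why: Amine-catalysed oxa-Michael addition of an alcohol to an ynone should give the thermodynamically preferred (E)-β-alkoxy enone.

Step 2
Reactants: 3 (1E)-1-[(4-methoxyphenyl)methoxy]pent-1-en-3-one
Product: 4 triethyl({(1E,3Z)-1-[(4-methoxyphenyl)methoxy]penta-1,3-dien-3-yl}oxy)silane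
Conditions: TESOTf, Et3N, Et2O, 0 °C
Reagents that add atoms: triethylsilyl trifluoromethanesulfonate, CC[Si](CC)(CC)OS(=O)(=O)C(F)(F)F
Why: Soft enolisation/silylation of the ethyl ketone should give the 2-siloxydiene with the Z enol ether (methyl cis to OSi), the geometry the key step needs.

Step 3
Reactants: 5 tert-butyl 2-(bromomethyl)prop-2-enoate; 6 methyl (2E)-3-(4,4,5,5-tetramethyl-1,3,2-dioxaborolan-2-yl)prop-2-enoate
Product: 7 6-tert-butyl 1-methyl (2E)-5-methylidenehex-2-enedioate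
Conditions: Pd(PPh3)4 (5 mol%), CsF, THF, 50 °C
Reagents that add atoms: none
Why: Suzuki–Miyaura allyl–alkenyl coupling through a symmetrical π-allylpalladium intermediate has no regiochemical issue, and fluoride activation avoids base-induced migration of the skipped diene.

Step 4
Reactants: 7 6-tert-butyl 1-methyl (2E)-5-methylidenehex-2-enedioate
Product: 8 6-tert-butyl 1-methyl (3E)-2-diazo-5-methylidenehex-3-enedioate
Conditions: p-ABSA, DBU, MeCN, 0 °C
Reagents that add atoms: 4-acetamidobenzenesulfonyl azide, CC(=O)Nc1ccc(cc1)S(=O)(=O)N=[N+]=[N-]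
Why: Regitz diazo transfer to the dienolate formed at the doubly allylic CH2 should occur at the carbon α to the methyl ester and give the (E)-vinyldiazoacetate.

Step 5
Reactants: 8 6-tert-butyl 1-methyl (3E)-2-diazo-5-methylidenehex-3-enedioate; 4 triethyl({(1E,3Z)-1-[(4-methoxyphenyl)methoxy]penta-1,3-dien-3-yl}oxy)silane
Product: 11 methyl (3S,4R,7S)-3-[3-(tert-butoxy)-3-oxoprop-1-en-2-yl]-4-[(4-methoxyphenyl)methoxy]-7-methyl-6-[(triethylsilyl)oxy]cyclohepta-1,5-diene-1-carboxylate, via rhodium carbenoid 9 (not isolated), via cis-divinylcyclopropane 10 (not isolated)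
Conditions: Rh2(S-DOSP)4 (1 mol%), hexanes, slow addition of 8 to 4 (2 equiv), −40 °C to rt; then 40 °C
Reagents that add atoms: none
Why: Rh2(S-DOSP)4 converts 8 into the donor/acceptor carbenoid 9, whose carbenoid carbon (future C5) cyclopropanates the electron-rich C6=C7 silyl enol ether of 4 to give cis-divinylcyclopropane 10; its C5–C7 bond then breaks while C3a–C8a forms in a boat Cope rearrangement, so C5–C6 and C3a–C8a are both made in one operation. The closest known reaction type is the tandem cyclopropanation/Cope rearrangement (formal [4+3] cycloaddition) of vinyldiazoacetates with oxygenated dienes such as 1-alkoxy- and 2-siloxybutadienes. The cyclopropane closes by intermolecular [2+1] addition and the cycloheptadiene by a concerted ring-expanding [3,3] shift, so no ring is closed by an ionic or radical cyclisation. C6 is fixed by the stereospecific cyclopropanation of the Z enol ether (methyl trans to both vinyl groups), C3a and C8a by the boat transition state, in which the E substituents of both vinyl termini end cis to each other and to the C6 methyl, and the absolute sense by the chiral prolinate ligands. The step needs attack at C6=C7 instead of C8=C8a and at the carbenoid carbon instead of the distal dienyl carbon: the siloxy donor and the trans geometry of the C8=C8a enol ether secure the first, the substituted vinyl terminus, hexanes and low temperature the second.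

Step 6
Reactants: 11 methyl (3S,4R,7S)-3-[3-(tert-butoxy)-3-oxoprop-1-en-2-yl]-4-[(4-methoxyphenyl)methoxy]-7-methyl-6-[(triethylsilyl)oxy]cyclohepta-1,5-diene-1-carboxylate
Product: 13 methyl (3S,4R,5S,7S)-3-[3-(tert-butoxy)-3-oxoprop-1-en-2-yl]-5-hydroxy-4-[(4-methoxyphenyl)methoxy]-7-methyl-6-oxocyclohept-1-ene-1-carboxylate, via siloxy epoxide 12 (not isolated)
Conditions: DMDO, acetone/CH2Cl2, −78 to −40 °C; then AcOH, H2O, THF, 0 °C
Reagents that add atoms: dimethyldioxirane, CC1(C)OO1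
Why: Rubottom oxidation: the dioxirane should epoxidise only the electron-rich silyl enol ether, from the face opposite to the three cis substituents (C8a ether, C3a side chain, C6 methyl), which places the C8 oxygen trans to the C8a oxygen before acid opens the siloxy epoxide to the α-hydroxy ketone.

Step 7
Reactants: 14 but-2-yn-1-ol
Product: 15 1-methoxybut-2-yne
Conditions: NaH, MeI, THF, 0 °C to rt
Reagents that add atoms: iodomethane, CI
Why: Williamson etherification of a primary propargylic alkoxide.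

Step 8
Reactants: 15 1-methoxybut-2-yne
Product: 16 1-methoxybuta-1,2-diene
Conditions: KOtBu (20 mol%), THF, 40 °C; distil
Reagents that add atoms: none
Why: Base-catalysed propargyl-to-allenyl isomerisation of a 2-alkynyl ether should stop at the 1-alkoxyallene if conversion is monitored and the product is distilled off.

Step 9
Reactants: 13 methyl (3S,4R,5S,7S)-3-[3-(tert-butoxy)-3-oxoprop-1-en-2-yl]-5-hydroxy-4-[(4-methoxyphenyl)methoxy]-7-methyl-6-oxocyclohept-1-ene-1-carboxylate; 16 1-methoxybuta-1,2-diene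
Product: 20 methyl (3S,4R,5S,6S,7S)-6-[(2E)-but-2-enoyl]-3-[3-(tert-butoxy)-3-oxoprop-1-en-2-yl]-5,6-dihydroxy-4-[(4-methoxyphenyl)methoxy]-7-methylcyclohept-1-ene-1-carboxylate, via lithiated methoxybutadiene 17 (not isolated), via organocerium reagent 18 (not isolated), via allenyl ether adduct 19 (not isolated)
Conditions: 16 (3 equiv), n-BuLi, THF, −40 °C; CeCl3, −78 °C; add 13, −78 °C; then 1 M HCl, THF, 0 °C
Reagents that add atoms: water, O
Why: The α-metallated alkoxyallene is an enoyl anion equivalent and the organocerium form should add to the enolisable ketone without deprotonation; chelation of the C8 alkoxide with the ketone leaves the face anti to the C6 methyl open, so the new C–C bond should form cis to the C8 oxygen (C7–OH trans to C8–O), and acid hydrolysis of the enol ether should give the (E)-enone.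

Step 10
Reactants: 20 methyl (3S,4R,5S,6S,7S)-6-[(2E)-but-2-enoyl]-3-[3-(tert-butoxy)-3-oxoprop-1-en-2-yl]-5,6-dihydroxy-4-[(4-methoxyphenyl)methoxy]-7-methylcyclohept-1-ene-1-carboxylate; 21 (2S)-2-methylbutanoic acid
Product: 22 methyl (3S,4R,5S,6S,7S)-6-[(2E)-but-2-enoyl]-3-[3-(tert-butoxy)-3-oxoprop-1-en-2-yl]-6-hydroxy-4-[(4-methoxyphenyl)methoxy]-7-methyl-5-{[(2S)-2-methylbutanoyl]oxy}cyclohept-1-ene-1-carboxylate
Conditions: DIC, DMAP (cat.), CH2Cl2, 0 °C to rt
Reagents that add atoms: none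
Why: Steglich esterification should acylate only the secondary C8 hydroxyl, the tertiary α-ketol hydroxyl being too hindered, and the mild conditions should keep the acid stereocentre intact.

Step 11
Reactants: 22 methyl (3S,4R,5S,6S,7S)-6-[(2E)-but-2-enoyl]-3-[3-(tert-butoxy)-3-oxoprop-1-en-2-yl]-6-hydroxy-4-[(4-methoxyphenyl)methoxy]-7-methyl-5-{[(2S)-2-methylbutanoyl]oxy}cyclohept-1-ene-1-carboxylate
Product: 23 methyl (3S,4R,5S,6S,7S)-6-[(2E)-but-2-enoyl]-3-[3-(tert-butoxy)-3-oxoprop-1-en-2-yl]-4-[(4-methoxyphenyl)methoxy]-7-methyl-5-{[(2S)-2-methylbutanoyl]oxy}-6-[(triethylsilyl)oxy]cyclohept-1-ene-1-carboxylate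
Conditions: TESOTf, 2,6-lutidine, CH2Cl2, −40 to 0 °C
Reagents that add atoms: triethylsilyl trifluoromethanesulfonate, CC[Si](CC)(CC)OS(=O)(=O)C(F)(F)F
Why: Silyl triflate silylation of the tertiary alcohol blocks it from adding to the isocyanate generated in step 13.

Step 12
Reactants: 23 methyl (3S,4R,5S,6S,7S)-6-[(2E)-but-2-enoyl]-3-[3-(tert-butoxy)-3-oxoprop-1-en-2-yl]-4-[(4-methoxyphenyl)methoxy]-7-methyl-5-{[(2S)-2-methylbutanoyl]oxy}-6-[(triethylsilyl)oxy]cyclohept-1-ene-1-carboxylate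
Product: 24 (3S,4R,5S,6S,7S)-6-[(2E)-but-2-enoyl]-3-[3-(tert-butoxy)-3-oxoprop-1-en-2-yl]-4-[(4-methoxyphenyl)methoxy]-7-methyl-5-{[(2S)-2-methylbutanoyl]oxy}-6-[(triethylsilyl)oxy]cyclohept-1-ene-1-carboxylic acid
Conditions: Me3SnOH, 1,2-dichloroethane, 70 °C; then 0.1 M HCl wash
Reagents that add atoms: trimethyltin hydroxide, C[Sn](C)(C)O
Why: Trimethyltin hydroxide hydrolysis should be selective for the methyl ester over the tert-butyl and the hindered secondary ester and is neutral enough to spare the enone and the silyl ether.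

Step 13
Reactants: 24 (3S,4R,5S,6S,7S)-6-[(2E)-but-2-enoyl]-3-[3-(tert-butoxy)-3-oxoprop-1-en-2-yl]-4-[(4-methoxyphenyl)methoxy]-7-methyl-5-{[(2S)-2-methylbutanoyl]oxy}-6-[(triethylsilyl)oxy]cyclohept-1-ene-1-carboxylic acid
Product: 27 (1S,2S,3R,6S,7R)-2-[(2E)-but-2-enoyl]-6-[3-(tert-butoxy)-3-oxoprop-1-en-2-yl]-7-[(4-methoxyphenyl)methoxy]-3-methyl-4-oxo-2-[(triethylsilyl)oxy]cycloheptyl (2S)-2-methylbutanoate, via acyl azide 25 (not isolated), via vinyl isocyanate 26 (not isolated)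
Conditions: DPPA, Et3N, toluene, rt then 80 °C; then AcOH, H2O, THF, 40 °C
Reagents that add atoms: water, O
Why: Curtius rearrangement of the α,β-unsaturated acyl azide gives the vinyl isocyanate, whose hydrolysis through the enamine should unveil the C5 ketone with protonation at C4, leaving C6 untouched.

Step 14
Reactants: 27 (1S,2S,3R,6S,7R)-2-[(2E)-but-2-enoyl]-6-[3-(tert-butoxy)-3-oxoprop-1-en-2-yl]-7-[(4-methoxyphenyl)methoxy]-3-methyl-4-oxo-2-[(triethylsilyl)oxy]cycloheptyl (2S)-2-methylbutanoate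
Product: 29 (3aS,6R,7S,8S,8aR)-7-[(2E)-but-2-enoyl]-7-hydroxy-6-methyl-3-methylidene-2,5-dioxooctahydro-2H-cyclohepta[b]furan-8-yl (2S)-2-methylbutanoate, via hydroxy acid 28 (not isolated)
Conditions: TFA, anisole, CH2Cl2, 0 °C to rt; concentrate; toluene, 40 °C
Reagents that add atoms: none
Why: Acidolysis should remove the 4-methoxybenzyl ether (cation trapped by anisole), the tert-butyl ester and the silyl ether, and the cis γ-hydroxy acrylic acid should lactonise to the α-methylene-γ-butyrolactone.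

**Compound list**

1 | pent-1-yn-3-one | CCC(=O)C#C | starting material
2 | 4-methoxybenzyl alcohol | COc1ccc(CO)cc1 | starting material
3 | (1E)-1-[(4-methoxyphenyl)methoxy]pent-1-en-3-one | CCC(=O)/C=C/OCc1ccc(OC)cc1 | intermediate
4 | triethyl({(1E,3Z)-1-[(4-methoxyphenyl)methoxy]penta-1,3-dien-3-yl}oxy)silane | C/C=C(\O[Si](CC)(CC)CC)/C=C/OCc1ccc(OC)cc1 | intermediate
5 | tert-butyl 2-(bromomethyl)prop-2-enoate | C=C(CBr)C(=O)OC(C)(C)C | starting material
6 | methyl (2E)-3-(4,4,5,5-tetramethyl-1,3,2-dioxaborolan-2-yl)prop-2-enoate | COC(=O)/C=C/B1OC(C)(C)C(C)(C)O1 | starting material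
7 | 6-tert-butyl 1-methyl (2E)-5-methylidenehex-2-enedioate | COC(=O)/C=C/CC(=C)C(=O)OC(C)(C)C | intermediate
8 | 6-tert-butyl 1-methyl (3E)-2-diazo-5-methylidenehex-3-enedioate | COC(=O)C(=[N+]=[N-])/C=C/C(=C)C(=O)OC(C)(C)C | intermediate
9 | rhodium carbenoid from 8 (catalyst ligands omitted in the SMILES) | COC(=O)C(=[Rh])/C=C/C(=C)C(=O)OC(C)(C)C | intermediate
10 | methyl (1R,2R,3S)-1-[(1E)-4-(tert-butoxy)-3-methylidene-4-oxobut-1-en-1-yl]-2-{(E)-2-[(4-methoxyphenyl)methoxy]ethenyl}-3-methyl-2-[(triethylsilyl)oxy]cyclopropane-1-carboxylate | C[C@H]1[C@](C(=O)OC)(/C=C/C(=C)C(=O)OC(C)(C)C)[C@]1(O[Si](CC)(CC)CC)/C=C/OCc1ccc(OC)cc1 | intermediate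
11 | methyl (3S,4R,7S)-3-[3-(tert-butoxy)-3-oxoprop-1-en-2-yl]-4-[(4-methoxyphenyl)methoxy]-7-methyl-6-[(triethylsilyl)oxy]cyclohepta-1,5-diene-1-carboxylate | COc1ccc(cc1)CO[C@@H]2[C@H](C(=C)C(=O)OC(C)(C)C)C=C(C(=O)OC)[C@H](C)C(O[Si](CC)(CC)CC)=C2 | intermediate
12 | siloxy epoxide of 11 across C5–C6 of the cycloheptadiene (oxygen on the face opposite to the C3, C4 and C7 substituents) | COc1ccc(cc1)CO[C@@H]2[C@H](C(=C)C(=O)OC(C)(C)C)C=C(C(=O)OC)[C@H](C)[C@@]3(O[Si](CC)(CC)CC)O[C@@H]23 | intermediate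
13 | methyl (3S,4R,5S,7S)-3-[3-(tert-butoxy)-3-oxoprop-1-en-2-yl]-5-hydroxy-4-[(4-methoxyphenyl)methoxy]-7-methyl-6-oxocyclohept-1-ene-1-carboxylate | COc1ccc(cc1)CO[C@@H]2[C@H](C(=C)C(=O)OC(C)(C)C)C=C(C(=O)OC)[C@H](C)C(=O)[C@H]2O | intermediate
14 | but-2-yn-1-ol | CC#CCO | starting material
15 | 1-methoxybut-2-yne | CC#CCOC | intermediate
16 | 1-methoxybuta-1,2-diene | CC=C=COC | intermediate
17 | 1-lithio-1-methoxybuta-1,2-diene | CC=C=C([Li])OC | intermediate
18 | dichloro(1-methoxybuta-1,2-dien-1-yl)cerium | CC=C=C(OC)[Ce](Cl)Cl | intermediate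
19 | methyl (3S,4R,5S,6S,7S)-3-[3-(tert-butoxy)-3-oxoprop-1-en-2-yl]-5,6-dihydroxy-6-(1-methoxybuta-1,2-dien-1-yl)-4-[(4-methoxyphenyl)methoxy]-7-methylcyclohept-1-ene-1-carboxylate (allene axis unassigned) | COc1ccc(cc1)CO[C@@H]2[C@H](C(=C)C(=O)OC(C)(C)C)C=C(C(=O)OC)[C@H](C)[C@@](O)(C(OC)=C=CC)[C@H]2O | intermediate
20 | methyl (3S,4R,5S,6S,7S)-6-[(2E)-but-2-enoyl]-3-[3-(tert-butoxy)-3-oxoprop-1-en-2-yl]-5,6-dihydroxy-4-[(4-methoxyphenyl)methoxy]-7-methylcyclohept-1-ene-1-carboxylate | COc1ccc(cc1)CO[C@@H]2[C@H](C(=C)C(=O)OC(C)(C)C)C=C(C(=O)OC)[C@H](C)[C@@](O)(C(=O)/C=C/C)[C@H]2O | intermediate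
21 | (2S)-2-methylbutanoic acid | CC[C@H](C)C(=O)O | starting material
22 | methyl (3S,4R,5S,6S,7S)-6-[(2E)-but-2-enoyl]-3-[3-(tert-butoxy)-3-oxoprop-1-en-2-yl]-6-hydroxy-4-[(4-methoxyphenyl)methoxy]-7-methyl-5-{[(2S)-2-methylbutanoyl]oxy}cyclohept-1-ene-1-carboxylate | COc1ccc(cc1)CO[C@@H]2[C@H](C(=C)C(=O)OC(C)(C)C)C=C(C(=O)OC)[C@H](C)[C@@](O)(C(=O)/C=C/C)[C@H]2OC(=O)[C@@H](C)CC | intermediate
23 | methyl (3S,4R,5S,6S,7S)-6-[(2E)-but-2-enoyl]-3-[3-(tert-butoxy)-3-oxoprop-1-en-2-yl]-4-[(4-methoxyphenyl)methoxy]-7-methyl-5-{[(2S)-2-methylbutanoyl]oxy}-6-[(triethylsilyl)oxy]cyclohept-1-ene-1-carboxylate | COc1ccc(cc1)CO[C@@H]2[C@H](C(=C)C(=O)OC(C)(C)C)C=C(C(=O)OC)[C@H](C)[C@@](O[Si](CC)(CC)CC)(C(=O)/C=C/C)[C@H]2OC(=O)[C@@H](C)CC | intermediate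
24 | (3S,4R,5S,6S,7S)-6-[(2E)-but-2-enoyl]-3-[3-(tert-butoxy)-3-oxoprop-1-en-2-yl]-4-[(4-methoxyphenyl)methoxy]-7-methyl-5-{[(2S)-2-methylbutanoyl]oxy}-6-[(triethylsilyl)oxy]cyclohept-1-ene-1-carboxylic acid | COc1ccc(cc1)CO[C@@H]2[C@H](C(=C)C(=O)OC(C)(C)C)C=C(C(=O)O)[C@H](C)[C@@](O[Si](CC)(CC)CC)(C(=O)/C=C/C)[C@H]2OC(=O)[C@@H](C)CC | intermediate
25 | carbonyl azide of acid 24 (same configuration) | COc1ccc(cc1)CO[C@@H]2[C@H](C(=C)C(=O)OC(C)(C)C)C=C(C(=O)N=[N+]=[N-])[C@H](C)[C@@](O[Si](CC)(CC)CC)(C(=O)/C=C/C)[C@H]2OC(=O)[C@@H](C)CC | intermediate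
26 | vinyl isocyanate from 25 (N=C=O in place of the ring carboxyl, same configuration) | COc1ccc(cc1)CO[C@@H]2[C@H](C(=C)C(=O)OC(C)(C)C)C=C(N=C=O)[C@H](C)[C@@](O[Si](CC)(CC)CC)(C(=O)/C=C/C)[C@H]2OC(=O)[C@@H](C)CC | intermediate
27 | (1S,2S,3R,6S,7R)-2-[(2E)-but-2-enoyl]-6-[3-(tert-butoxy)-3-oxoprop-1-en-2-yl]-7-[(4-methoxyphenyl)methoxy]-3-methyl-4-oxo-2-[(triethylsilyl)oxy]cycloheptyl (2S)-2-methylbutanoate | COc1ccc(cc1)CO[C@@H]2[C@H](C(=C)C(=O)OC(C)(C)C)CC(=O)[C@H](C)[C@@](O[Si](CC)(CC)CC)(C(=O)/C=C/C)[C@H]2OC(=O)[C@@H](C)CC | intermediate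
28 | 2-[(1S,2R,3S,4S,5R)-4-[(2E)-but-2-enoyl]-2,4-dihydroxy-5-methyl-3-{[(2S)-2-methylbutanoyl]oxy}-6-oxocycloheptyl]prop-2-enoic acid | O[C@@H]2[C@H](C(=C)C(=O)O)CC(=O)[C@H](C)[C@@](O)(C(=O)/C=C/C)[C@H]2OC(=O)[C@@H](C)CC | intermediate
29 | (3aS,6R,7S,8S,8aR)-7-[(2E)-but-2-enoyl]-7-hydroxy-6-methyl-3-methylidene-2,5-dioxooctahydro-2H-cyclohepta[b]furan-8-yl (2S)-2-methylbutanoate | C=C1C(=O)O[C@@H]2[C@H]1CC(=O)[C@H](C)[C@@](O)(C(=O)/C=C/C)[C@H]2OC(=O)[C@@H](C)CC | target

**Step count.** Total: 14 steps. Longest linear sequence: 10 steps (1, 2, 5, 6, 9, 10, 11, 12, 13, 14; the diazo branch 3, 4 joins at step 5 with the same length, the allene branch 7, 8 joins at step 9).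

**Steps most likely to fail**

Step 5. The dienyl carbenoid may be attacked at its distal methylidene carbon instead of the carbenoid carbon, or the donor–acceptor cyclopropane may open before the Cope shift, and either would erode yield and enantiocontrol. The fallback sets out from diene 4 and uses a carbenoid without the extra alkene. Cross-metathesis of methyl acrylate with tert-butyl pent-4-enoate (second-generation Hoveyda–Grubbs catalyst) gives 6-tert-butyl 1-methyl (2E)-hex-2-enedioate F1. Diazo transfer (p-ABSA, DBU) gives 6-tert-butyl 1-methyl (3E)-2-diazohex-3-enedioate F2. The same Rh2(S-DOSP)4 cyclopropanation/Cope reaction with 4 should give methyl (3R,4R,7S)-3-[2-(tert-butoxy)-2-oxoethyl]-4-[(4-methoxyphenyl)methoxy]-7-methyl-6-[(triethylsilyl)oxy]cyclohepta-1,5-diene-1-carboxylate F3. Its tert-butyl ester enolate (LDA, THF, −78 °C) is aminomethylated with Eschenmoser's salt to the Mannich base F4, methylated (MeI) to the ammonium iodide F5, and DBU elimination returns to the route at 11.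

Step 9. The basic reagent may enolise the ketone toward the doubly activated C–H next to it, eliminate the β-ether, or add to the wrong face. The fallback sets out from 13 and uses a small, far less basic nucleophile, building the enone afterwards. Ethynylmagnesium bromide with CeCl3 should give the ethynyl carbinol, methyl (3S,4R,5S,6R,7S)-3-[3-(tert-butoxy)-3-oxoprop-1-en-2-yl]-6-ethynyl-5,6-dihydroxy-4-[(4-methoxyphenyl)methoxy]-7-methylcyclohept-1-ene-1-carboxylate F6. Gold-catalysed hydration (Ph3PAuNTf2, aqueous dioxane) gives the 6-acetyl diol F7. TMSOTf/Et3N gives the tris-silylated enol ether F8. Mukaiyama aldol addition to acetaldehyde (BF3·OEt2, −78 °C) and desilylation give the 6-(3-hydroxybutanoyl) diol F9, and acid-catalysed dehydration (p-TsOH, CH2Cl2) returns to the route at 20.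

Step 13. Activation of the hindered acid may be slow, hydrolysis of the vinyl isocyanate may stall, or the methyl-bearing centre next to the new ketone may epimerise under the hydrolysis conditions. The fallback sets out from 24 and degrades the carboxyl by oxidation instead of rearrangement. Thioesterification (EtSH, DIC, DMAP) gives the S-ethyl thioester F10. Fukuyama reduction (Et3SiH, Pd/C, acetone, short contact time) gives the enal F11. Baeyer–Villiger oxidation with alkenyl migration (mCPBA, NaHCO3, CH2Cl2) gives the enol formate F12, and mild methanolysis (KHCO3, MeOH, 0 °C) returns to the route at 27.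

**Further compounds**

F1 | step 5 | 6-tert-butyl 1-methyl (2E)-hex-2-enedioate | COC(=O)/C=C/CCC(=O)OC(C)(C)C
F2 | step 5 | 6-tert-butyl 1-methyl (3E)-2-diazohex-3-enedioate | COC(=O)C(=[N+]=[N-])/C=C/CC(=O)OC(C)(C)C
F3 | step 5 | methyl (3R,4R,7S)-3-[2-(tert-butoxy)-2-oxoethyl]-4-[(4-methoxyphenyl)methoxy]-7-methyl-6-[(triethylsilyl)oxy]cyclohepta-1,5-diene-1-carboxylate | COc1ccc(cc1)CO[C@@H]2[C@H](CC(=O)OC(C)(C)C)C=C(C(=O)OC)[C@H](C)C(O[Si](CC)(CC)CC)=C2
F4 | step 5 | Mannich base of F3, 3-[1-(tert-butoxy)-3-(dimethylamino)-1-oxopropan-2-yl] side chain (epimers at the new centre) | COc1ccc(cc1)CO[C@@H]2[C@H](C(CN(C)C)C(=O)OC(C)(C)C)C=C(C(=O)OC)[C@H](C)C(O[Si](CC)(CC)CC)=C2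
F5 | step 5 | trimethylammonium iodide of F4 | COc1ccc(cc1)CO[C@@H]2[C@H](C(C[N+](C)(C)C)C(=O)OC(C)(C)C)C=C(C(=O)OC)[C@H](C)C(O[Si](CC)(CC)CC)=C2.[I-]
F6 | step 9 | methyl (3S,4R,5S,6R,7S)-3-[3-(tert-butoxy)-3-oxoprop-1-en-2-yl]-6-ethynyl-5,6-dihydroxy-4-[(4-methoxyphenyl)methoxy]-7-methylcyclohept-1-ene-1-carboxylate | COc1ccc(cc1)CO[C@@H]2[C@H](C(=C)C(=O)OC(C)(C)C)C=C(C(=O)OC)[C@H](C)[C@@](O)(C#C)[C@H]2O
F7 | step 9 | methyl (3S,4R,5S,6S,7S)-6-acetyl-3-[3-(tert-butoxy)-3-oxoprop-1-en-2-yl]-5,6-dihydroxy-4-[(4-methoxyphenyl)methoxy]-7-methylcyclohept-1-ene-1-carboxylate | COc1ccc(cc1)CO[C@@H]2[C@H](C(=C)C(=O)OC(C)(C)C)C=C(C(=O)OC)[C@H](C)[C@@](O)(C(C)=O)[C@H]2O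
F8 | step 9 | tris(trimethylsilyl) derivative of F7 (both hydroxyls silylated, acetyl as its silyl enol ether) | COc1ccc(cc1)CO[C@@H]2[C@H](C(=C)C(=O)OC(C)(C)C)C=C(C(=O)OC)[C@H](C)[C@@](O[Si](C)(C)C)(C(=C)O[Si](C)(C)C)[C@H]2O[Si](C)(C)C
F9 | step 9 | 6-(3-hydroxybutanoyl) analogue of 20 (epimers at the new carbinol) | COc1ccc(cc1)CO[C@@H]2[C@H](C(=C)C(=O)OC(C)(C)C)C=C(C(=O)OC)[C@H](C)[C@@](O)(C(=O)CC(C)O)[C@H]2O
F10 | step 13 | S-ethyl thioester of acid 24 | COc1ccc(cc1)CO[C@@H]2[C@H](C(=C)C(=O)OC(C)(C)C)C=C(C(=O)SCC)[C@H](C)[C@@](O[Si](CC)(CC)CC)(C(=O)/C=C/C)[C@H]2OC(=O)[C@@H](C)CC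
F11 | step 13 | enal corresponding to 24 (CHO in place of CO2H) | COc1ccc(cc1)CO[C@@H]2[C@H](C(=C)C(=O)OC(C)(C)C)C=C(C=O)[C@H](C)[C@@](O[Si](CC)(CC)CC)(C(=O)/C=C/C)[C@H]2OC(=O)[C@@H](C)CC
F12 | step 13 | enol formate corresponding to 27 (OCHO on the ring alkene carbon) | COc1ccc(cc1)CO[C@@H]2[C@H](C(=C)C(=O)OC(C)(C)C)C=C(OC=O)[C@H](C)[C@@](O[Si](CC)(CC)CC)(C(=O)/C=C/C)[C@H]2OC(=O)[C@@H](C)CC
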